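**Retrosynthetic overview**
1. The one strategic disconnection is the diarylmethane bond between the benzylic CH2 of the dibromocatechol ring (ring B) and C2 of the methoxyresorcinol ring (ring A); both benzene rings are bought and no ring is formed in the route.
2. Ring B: creosol 1 → vicinal dibromide 2 → catechol 3 → bis-silyl ether 4, a toluene whose benzylic carbon is still CH3. Ring A: commercial methyl 3,5-dihydroxy-4-methoxybenzoate 5.
3. Union: anodic cross-dehydrogenative coupling of the benzylic C–H of 4 with the aryl C2–H of 5, two natively nucleophilic carbons. The anode reverses the polarity of the benzylic carbon, which is stored as aminosulfonium ion 6 and gives 7; ester reduction (8) and fluoride desilylation (9) follow.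
4. Enabling feature: in ring B the CH3 carbon is para to the C4′ oxygen, so the ring radical cation loses the benzylic proton and the resulting cation is oxygen-stabilised. In ring A, C2 is ortho to C3–OH and para to C5–OH, C4 is blocked by OMe, and the mirror plane through C1/C4 makes C2 and C6 the same carbon, so only one mono-benzyl product can form.

Key step: step 4

Remarks on the chemistry:
- The target has no stereocentre and no stereogenic axis. It is achiral, so no enantiocontrol is needed and no SMILES carries stereo descriptors.
- Locants used: ring A C1 (CH2OH carbon), C2 (benzyl-bearing carbon), C3 (OH), C4 (OMe), C5 (OH), C6 (H); ring B C1′ (benzylic), C2′/C3′ (Br), C4′/C5′ (O), C6′ (H).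
- The mediator in step 4 is S,S-diphenyl-N-tosylsulfilimine, Ph2S=NTs, Cc1ccc(cc1)S(=O)(=O)N=S(c1ccccc1)c1ccccc1. It is regenerated in the coupling. The overall cell reaction is 4 + 5 → 7 + H2; TfOH in the catholyte serves only as the proton reservoir for the cathode.

**Step 1**
Reactants: 1 creosol (2-methoxy-4-methylphenol)
Product: 2 2,3-dibromo-6-methoxy-4-methylphenol
Conditions: Br2 (2.05 equiv), AcOH, 0 °C → rt
Reagents that add atoms: bromine, BrBr
Why: Electrophilic aromatic bromination, in which the free phenol directs one bromine ortho to OH and the methoxy group directs the other para to itself, so either order of entry converges on the vicinal dibromide while the hindered position between OMe and CH3 should stay untouched.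

**Step 2**
Reactants: 2 2,3-dibromo-6-methoxy-4-methylphenol
Product: 3 3,4-dibromo-5-methylbenzene-1,2-diol
Conditions: BBr3 (3 equiv), CH2Cl2, −78 °C → rt; H2O
Reagents that add atoms: none
Why: BBr3 cleavage of the aryl methyl ether (boron–oxonium complex, SN2 loss of MeBr, hydrolysis) should free the catechol, with the aryl bromides and the methyl group inert.

**Step 3**
Reactants: 3 3,4-dibromo-5-methylbenzene-1,2-diol
Product: 4 2,3-dibromo-4,5-bis(tert-butyldimethylsilyloxy)toluene
Conditions: TBSCl (2.5 equiv), imidazole (5 equiv), DMAP (cat.), DMF, rt → 40 °C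
Reagents that add atoms: tert-butyldimethylsilyl chloride (TBSCl), CC(C)(C)[Si](C)(C)Cl
Why: Imidazole-mediated silylation of both phenols should give a catechol bis-silyl ether that keeps an oxygen donor para to the methyl group, tolerates the non-nucleophilic anolyte, and can later be removed by fluoride without touching the ring A methyl ether.

**Step 4**
Reactants: 4 2,3-dibromo-4,5-bis(tert-butyldimethylsilyloxy)toluene; 5 methyl 3,5-dihydroxy-4-methoxybenzoate
Product: 7 methyl 2-[[2,3-dibromo-4,5-bis(tert-butyldimethylsilyloxy)phenyl]methyl]-3,5-dihydroxy-4-methoxybenzoate, via {N-[[2,3-dibromo-4,5-bis(tert-butyldimethylsilyloxy)phenyl]methyl]-4-methylbenzenesulfonamido}diphenylsulfonium tetrakis(pentafluorophenyl)borate 6 (not isolated)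
Conditions: Ph2S=NTs (1.5 equiv), Bu4NB(C6F5)4/CH2Cl2, divided cell, carbon-felt anode, Pt cathode (TfOH in catholyte), constant current, 2.2 F/mol, 0 °C; then current off, 5 (2 equiv, in CH2Cl2/HFIP), rt → 40 °C
Reagents that add atoms: none
Why: Anodic oxidation of 4 gives the arene radical cation, which loses a proton from the CH3 group para to the C4′ silyloxy oxygen and a second electron to give an oxygen-stabilised benzyl cation that the sulfilimine nitrogen captures as aminosulfonium ion 6; once the current is off, 6 ionises reversibly and the benzyl cation attacks C2 of 5 in a Friedel–Crafts (SEAr) step that returns the sulfilimine, while the two hydrogens leave as H2 at the cathode. The closest known reaction type is the anodic benzylic C–H/aromatic C–H cross-coupling through pooled benzylaminosulfonium ions (stabilised cation pool), a cross-dehydrogenative union of two natively nucleophilic carbons made possible by anodic polarity reversal of the benzylic one. No ring is closed and no stereocentre is formed. Chemoselectivity rests on separation in time: the easily oxidised phenol 5 and the still more electron-rich product 7 never meet the anode, and no low-valent metal is present that could insert into the two C–Br bonds. Site selectivity in 4 rests on the methyl group being the only C–H position conjugated para to oxygen (the single ring C–H, C6′, is flanked by CH3 and OSi), and in 5 on C2 being ortho to C3–OH and para to C5–OH, with C4 blocked by OMe and C2/C6 equivalent by symmetry. Mono-benzylation should be favoured by the excess of 5 and by the steric shielding that the first benzyl group and the ester impose on the product.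

**Step 5**
Reactants: 7 methyl 2-[[2,3-dibromo-4,5-bis(tert-butyldimethylsilyloxy)phenyl]methyl]-3,5-dihydroxy-4-methoxybenzoate
Product: 8 4-[[2,3-dibromo-4,5-bis(tert-butyldimethylsilyloxy)phenyl]methyl]-5-(hydroxymethyl)-2-methoxybenzene-1,3-diol
Conditions: DIBAL-H (6 equiv), CH2Cl2, −78 → 0 °C; aq. Rochelle salt work-up
Reagents that add atoms: none
Why: DIBAL-H reduction of the aryl methyl ester to the benzylic alcohol, with the two phenols carried as aluminium phenoxides and the aryl bromides and aryl silyl ethers expected to be inert at or below 0 °C.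

**Step 6**
Reactants: 8 4-[[2,3-dibromo-4,5-bis(tert-butyldimethylsilyloxy)phenyl]methyl]-5-(hydroxymethyl)-2-methoxybenzene-1,3-diol
Product: 9 4-[(2,3-dibromo-4,5-dihydroxyphenyl)methyl]-5-(hydroxymethyl)-2-methoxybenzene-1,3-diol (CNP0333037.0)
Conditions: TBAF (2.5 equiv), AcOH (2.5 equiv), THF, 0 °C, Ar
Reagents that add atoms: none
Why: Fluoride cleavage of the two aryl Si–O bonds, buffered with acetic acid so that the air-sensitive bromocatechol is not held as a free phenoxide, should leave the aryl methyl ether, the benzylic alcohol and the C–Br bonds untouched.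

**Compound list**
1 | creosol (2-methoxy-4-methylphenol) | COc1cc(C)ccc1O | starting material
2 | 2,3-dibromo-6-methoxy-4-methylphenol | COc1cc(C)c(Br)c(Br)c1O | intermediate
3 | 3,4-dibromo-5-methylbenzene-1,2-diol | Cc1cc(O)c(O)c(Br)c1Br | intermediate
4 | 2,3-dibromo-4,5-bis(tert-butyldimethylsilyloxy)toluene | Cc1cc(O[Si](C)(C)C(C)(C)C)c(O[Si](C)(C)C(C)(C)C)c(Br)c1Br | intermediate
5 | methyl 3,5-dihydroxy-4-methoxybenzoate | COC(=O)c1cc(O)c(OC)c(O)c1 | starting material
6 | {N-[[2,3-dibromo-4,5-bis(tert-butyldimethylsilyloxy)phenyl]methyl]-4-methylbenzenesulfonamido}diphenylsulfonium tetrakis(pentafluorophenyl)borate | Cc1ccc(cc1)S(=O)(=O)N(Cc1cc(O[Si](C)(C)C(C)(C)C)c(O[Si](C)(C)C(C)(C)C)c(Br)c1Br)[S+](c1ccccc1)c1ccccc1.Fc1c(F)c(F)c(F)c(F)c1[B-](c1c(F)c(F)c(F)c(F)c1F)(c1c(F)c(F)c(F)c(F)c1F)c1c(F)c(F)c(F)c(F)c1F | intermediate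
7 | methyl 2-[[2,3-dibromo-4,5-bis(tert-butyldimethylsilyloxy)phenyl]methyl]-3,5-dihydroxy-4-methoxybenzoate | COC(=O)c1cc(O)c(OC)c(O)c1Cc1cc(O[Si](C)(C)C(C)(C)C)c(O[Si](C)(C)C(C)(C)C)c(Br)c1Br | intermediate
8 | 4-[[2,3-dibromo-4,5-bis(tert-butyldimethylsilyloxy)phenyl]methyl]-5-(hydroxymethyl)-2-methoxybenzene-1,3-diol | COc1c(O)cc(CO)c(Cc2cc(O[Si](C)(C)C(C)(C)C)c(O[Si](C)(C)C(C)(C)C)c(Br)c2Br)c1O | intermediate
9 | 4-[(2,3-dibromo-4,5-dihydroxyphenyl)methyl]-5-(hydroxymethyl)-2-methoxybenzene-1,3-diol | COc1c(O)cc(CO)c(Cc2cc(O)c(O)c(Br)c2Br)c1O | target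

**Step count**
Total steps: 6. Longest linear sequence: 6 (1 → 2 → 3 → 4 → 7 → 8 → 9); ring A component 5 is used as bought.

**Steps most likely to fail, with fallbacks**

Step 4. At the anode, attack of the sulfilimine on the ring radical cation or Si–O scission may compete with benzylic deprotonation. In the second stage, ionisation of the ortho-bromo-substituted sulfonium ion and capture by the ester-deactivated, flanked C2 may be slow, so that O-benzylation or double benzylation competes. The fallback sets out from 4 and comes back at 7. Radical benzylic bromination of 4 (NBS, AIBN, PhCF3, 80 °C, Wohl–Ziegler) should give 1-(bromomethyl)-2,3-dibromo-4,5-bis(tert-butyldimethylsilyloxy)benzene F1. F1 is then used in a classical Friedel–Crafts benzylation of 5 (2 equiv) in HFIP, or with catalytic ZnCl2 in CH2Cl2, to give 7.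

Step 1. Over-bromination at the remaining ring position, or incomplete second bromination, may leave mixtures that are hard to separate. The fallback sets out from 1 and comes back at 3, bypassing 2. Monobromination of 1 ortho to the phenol (Br2, 1.0 equiv, CH2Cl2, −20 °C) should give 2-bromo-6-methoxy-4-methylphenol F2. BBr3 demethylation should give 3-bromo-5-methylbenzene-1,2-diol F3. The second bromine is then introduced under control of the free catechol, para to the OH remote from the first bromine (Br2, 1.0 equiv, AcOH, rt), to give 3.

Step 5. The two aluminium phenoxides formed on ring A may deactivate the hindered ester, so that the reduction needs warming, at which aryl Si–O cleavage or C–Br reduction could begin. The fallback sets out from 7 and comes back at 9, bypassing 8. Silylation of the two ring A phenols (TBSOTf, 2,6-lutidine, CH2Cl2, 0 °C) should give methyl 2-[[2,3-dibromo-4,5-bis(tert-butyldimethylsilyloxy)phenyl]methyl]-3,5-bis(tert-butyldimethylsilyloxy)-4-methoxybenzoate F4. DIBAL-H reduction at −78 °C should then give [2-[[2,3-dibromo-4,5-bis(tert-butyldimethylsilyloxy)phenyl]methyl]-3,5-bis(tert-butyldimethylsilyloxy)-4-methoxyphenyl]methanol F5. Global desilylation (TBAF/AcOH, THF, 0 °C) gives 9.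

**Further compounds**
F1 | step 4 | 1-(bromomethyl)-2,3-dibromo-4,5-bis(tert-butyldimethylsilyloxy)benzene | BrCc1cc(O[Si](C)(C)C(C)(C)C)c(O[Si](C)(C)C(C)(C)C)c(Br)c1Br
F2 | step 1 | 2-bromo-6-methoxy-4-methylphenol | COc1cc(C)cc(Br)c1O
F3 | step 1 | 3-bromo-5-methylbenzene-1,2-diol | Cc1cc(O)c(O)c(Br)c1
F4 | step 5 | methyl 2-[[2,3-dibromo-4,5-bis(tert-butyldimethylsilyloxy)phenyl]methyl]-3,5-bis(tert-butyldimethylsilyloxy)-4-methoxybenzoate | COC(=O)c1cc(O[Si](C)(C)C(C)(C)C)c(OC)c(O[Si](C)(C)C(C)(C)C)c1Cc1cc(O[Si](C)(C)C(C)(C)C)c(O[Si](C)(C)C(C)(C)C)c(Br)c1Br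
F5 | step 5 | [2-[[2,3-dibromo-4,5-bis(tert-butyldimethylsilyloxy)phenyl]methyl]-3,5-bis(tert-butyldimethylsilyloxy)-4-methoxyphenyl]methanol | COc1c(O[Si](C)(C)C(C)(C)C)cc(CO)c(Cc2cc(O[Si](C)(C)C(C)(C)C)c(O[Si](C)(C)C(C)(C)C)c(Br)c2Br)c1O[Si](C)(C)C(C)(C)C
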